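(The constants used here were drawn at random within sensible limits; what happens was integrated by code.)

A leftover of starting complex has two ways to go, on through the first exchange or into side product, and the flasks below differ in what such a leftover meets.

    starting complex + incoming ligand → leaving ligand + complex with one exchanged (k1 = 0.17 L mol⁻¹ s⁻¹)
    complex with one exchanged + incoming ligand → leaving ligand + complex with two exchanged (k2 = 0.057 L mol⁻¹ s⁻¹)
    complex with two exchanged + incoming ligand → leaving ligand + complex with three exchanged (k3 = 0.024 L mol⁻¹ s⁻¹)
    complex with one exchanged + capture agent → trapped intermediate (k4 = 0.048 L mol⁻¹ s⁻¹)
    starting complex + complex with three exchanged → side product (k5 = 0.067 L mol⁻¹ s⁻¹)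

| setting | Friday's | Monday's | Wednesday's | Sunday's | Saturday's |
|---|---|---|---|---|---|
| starting complex | 0.10 M (in portions, 2, over 6.0 min) | 0.10 M | 0.10 M | 0.10 M | 0.10 M (fed, over 6.0 min) |
| incoming ligand | 0.180 M | 0.180 M (fed, over 6.0 min) | 0.180 M (fed, over 40 s) | 0.180 M | 0.180 M |
| leaving ligand | 0.100 M | 0.100 M | 0.100 M | 0.100 M | 0.100 M |
| capture agent | 0.0300 M | 0.0300 M | 0.0300 M | 0.0300 M | 0.0300 M |
| time | 15 min | 15 min | 15 min | 15 min | 15 min |
| remark | first portion at the start, last at 6.0 min | all else is in the flask from the start; the feed brings no volume worth counting | all else is in the flask from the start; the feed brings no volume worth counting | everything together at the start | all else is in the flask from the start; the feed brings no volume worth counting |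

- percent here means starting complex units held: one side product counts as two
- run time (Friday's): 15 min

- the flask that comes out highest in amount of side product, in percent of the starting complex charged, or "all alike" when all lie within 1.5 percentage points (Friday's / Monday's / Wednesday's / Sunday's / Saturday's / all alike)
- side product at the end, in percent of the starting complex charged, Friday's
- side product at the end, in percent of the starting complex charged, Monday's
- side product at the end, in percent of the starting complex charged, Wednesday's
- side product at the end, in percent of the starting complex charged, Sunday's
- side product at the end, in percent of the starting complex charged, Saturday's

We work in fractions of the charge: x is the incoming ligand over its own charge, and c is the complex with three exchanged over the starting complex charged. When we divide the rate at which the side step uses starting complex by the rate at which the first exchange uses it, the starting complex cancels: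

side step / first exchange = S · c / x

The diversion number S = 0.219 is the pull of the side step over that of the first exchange with both partners at their full charge, a selectivity factor. Friday's and Sunday's flasks have equal charges and so the same S, which means that this one number cannot part them, and the recipe has to supply c/x.

For Friday's second portion we suppose that the first portion has taken two ligands per complex, and we guess that half of that portion stands as complex with three exchanged:

x = 0.444, c = 0.250

S · c / x = 0.123

share of the portion diverted = 0.110

Each side product counts double and the portion is one of 2 equal parts of the charge, so our estimate for Friday's is 11.0 %. In Sunday's flask the starting complex has a half-life of 0.38 min by the first exchange alone with the other concentrations as charged, much shorter than the run of 15 min, so we expect most of it to meet x near one and c near nothing, and we commit to a low figure there.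

The forecast names Friday's, with 10 % (range 6.5 % to 14 %) where we reckoned 11.0 %, Saturday's at 6 %, Sunday's at 0.55 %, Wednesday's at 0.5 % and Monday's at 0.3 %, and it points to “most sharply Friday's second portion”.

The simulation gives 12.1 % for Friday's, 7.67 % for Saturday's, 2.50 % for Sunday's, 2.46 % for Wednesday's and 2.17 % for Monday's.

At 15.0 min Friday's flask holds c at 17.5 % and x at 5.50 %, so S · c / x is 0.697, and the first exchange uses starting complex just 1.4 times as fast as the side step does. The neighbour flask, Friday's recipe with 0.025 M of starting complex, has S = 0.0547, and at 15.0 min it holds c at 66.0 % and x at 65.2 %, so S · c / x reads 0.0554 with its starting complex at 0 %, and its side product stands at 1.87 % of its own charge, less than the 12.1 % of Friday's.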